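A direct plan would mono-O-prenylate the acetophenone 1-(2,6-dihydroxy-4-methoxyphenyl)ethanone A1 to the ether A2, silylate the second phenol and α-chlorinate the ketone to the chloromethyl ketone A3.
It would then condense A3 with the aldehyde 4-(tert-butyldimethylsilyloxy)benzaldehyde A4 in an asymmetric Darzens reaction, desilylate to the trans-epoxy ketone A5, and let the 2'-phenol open the oxirane to the 5-O-prenyl dihydroflavonol A6.
A para-Claisen–Cope shift of A6 would finish the target.
Weakest point (a), the Darzens condensation under a chiral ammonium salt: the absolute configuration of the whole molecule would rest on a reaction without close precedent for a di-ortho-substituted aryl chloromethyl ketone.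
Weakest point (b), the ring closure by phenol attack on the oxirane: 6-endo attack would have to beat 5-exo attack, and C2 would be set through an ionising para-oxybenzylic carbon, so with little kinetic control.
Weakest point (c), the final sigmatropic prenyl transfer: a Lewis acid at 85 °C would act on the finished ketol with free phenols, which can epimerise, dehydrate or oxidise, and arrest after the first shift would cost material at the last step.

**Retrosynthetic overview**
The route cuts the C2–C1′ bond: C2 of ring C is both the benzylic carbon that carries ring B and the β-carbon of the C4 ketone, so ring B can be delivered as an aryl nucleophile to C2 of a flat, achiral benzopyranone (rings A and C).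
Ring order: ring A is bought; ring C is closed first, as the aromatic 4H-chromen-4-one, by a one-carbon annulation; the prenyl group is moved from O5 to C8 on this robust chromone; ring B is joined last.
C2 is set by a catalytic asymmetric 1,4-arylation, and the C3 hydroxyl is then placed trans to the aryl group by oxidation of the enol silane, the chemical counterpart of the 3-hydroxylation of a flavanone.
There is no Darzens step and no oxirane opening, and the sigmatropic shift runs where there is no stereocenter, no ketol and no free benzylic alcohol.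

Key step: step 4

Assumption: the sense of induction in step 4 is taken from the accepted model for cyclohexenone, in which an (S)-biaryl bisphosphine gives the (S)-β-aryl ketone; if a test reaction shows the opposite sense, the (R)-ligand is used and nothing else changes.

Step 1
Reactants: 1 1-(2,6-dihydroxy-4-methoxyphenyl)ethanone; 2 1-bromo-3-methylbut-2-ene (prenyl bromide)
Product: 3 1-[2-hydroxy-4-methoxy-6-(3-methylbut-2-enyloxy)phenyl]ethanone
Conditions: K2CO3 (1.5 equiv), 2 (1.05 equiv), acetone, reflux
Reagents that add atoms: none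
Why: Williamson ether synthesis on a symmetric, chelated diol; after the first O-alkylation the remaining phenol stays hydrogen-bonded to the ketone and is much less nucleophilic, so the mono-ether should dominate; no stereocenter.

Step 2
Reactants: 3 1-[2-hydroxy-4-methoxy-6-(3-methylbut-2-enyloxy)phenyl]ethanone
Product: 5 7-methoxy-5-(3-methylbut-2-enyloxy)-4H-chromen-4-one, via enaminone 4 (not isolated)
Conditions: Me2NCH(OMe)2 (2 equiv), toluene, 95 °C; evaporate; then 1 M aq HCl, CH2Cl2, rt
Reagents that add atoms: N,N-dimethylformamide dimethyl acetal, COC(OC)N(C)C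
Why: Enaminone route to chromones: condensation at the acetyl methyl group, then acid-promoted 6-endo addition of the chelated phenol to the enaminone β-carbon and loss of dimethylamine close ring C as the aromatic pyranone; the aryl prenyl ether should tolerate dilute acid at room temperature; no stereocenter.

Step 3
Reactants: 5 7-methoxy-5-(3-methylbut-2-enyloxy)-4H-chromen-4-one
Product: 8 5-hydroxy-7-methoxy-8-(3-methylbut-2-enyl)-4H-chromen-4-one, via ortho-dienone 6 (not isolated), via para-dienone 7 (not isolated)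
Conditions: Eu(fod)3 [tris(6,6,7,7,8,8,8-heptafluoro-2,2-dimethyl-3,5-octanedionato)europium] (10 mol %), NaHCO3 (1 equiv), chlorobenzene, 85 °C
Reagents that add atoms: none
Why: Aromatic Claisen rearrangement from O5 to C6, Cope rearrangement on to the para carbon C8 and enolisation (para-Claisen–Cope sequence, accelerated by europium chelated between the C4 carbonyl and O5), as known for 5-O-prenyl flavonoids; the substrate is flat and achiral, so nothing can epimerise, and the C8 prenyl group cannot cyclise onto the para 5-OH.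

Step 4
Reactants: 8 5-hydroxy-7-methoxy-8-(3-methylbut-2-enyl)-4H-chromen-4-one; 9 [4-(tert-butyldimethylsilyloxy)phenyl]boronic acid
Product: 10 (2S)-2-[4-(tert-butyldimethylsilyloxy)phenyl]-5-hydroxy-7-methoxy-8-(3-methylbut-2-enyl)-2,3-dihydro-4H-chromen-4-one
Conditions: [Rh(OH)(cod)]2 (1.5 mol %, cod = 1,5-cyclooctadiene), (S)-MeO-F12-BIPHEP [(S)-6,6′-dimethoxy-2,2′-bis{bis(3,4,5-trifluorophenyl)phosphino}biphenyl] (3.6 mol %), 9 (2.5 equiv), CH2Cl2/H2O (10:1), 20–30 °C
Reagents that add atoms: none
Why: Hayashi–Miyaura asymmetric 1,4-addition: the aryl group passes from boron to the hydroxo rhodium bisphosphine complex, the aryl–rhodium bond adds across C2=C3 with the aryl group going to C2, and water protonates the oxa-π-allyl rhodium enolate at C3 and regenerates the hydroxo complex. The closest known reaction is this same addition of arylboronic acids to 4H-chromen-4-ones, including 5,7-dioxygenated ones, with an electron-poor biaryl bisphosphine in a two-phase medium at room temperature. The step closes no ring; it joins ring B to the finished A/C bicycle through the C2–C1′ bond and turns the flat chromone into the flavanone skeleton. The new stereocenter C2 is under catalyst control, and the (S)-ligand is expected to give 2S, which is the same spatial arrangement as 2R in the target, where the C3 hydroxyl changes the priorities. The step needs 1,4- over 1,2-addition and a product that does not reopen to the chalcone: the base-free medium and low temperature guard against retro-oxa-Michael opening, the hydrogen bond from 5-OH activates the enone, and the prenyl alkene and the aryl silyl ether are inert to the aryl–rhodium species.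

Step 5
Reactants: 10 (2S)-2-[4-(tert-butyldimethylsilyloxy)phenyl]-5-hydroxy-7-methoxy-8-(3-methylbut-2-enyl)-2,3-dihydro-4H-chromen-4-one
Product: 13 (2R,3R)-3,5-dihydroxy-2-(4-hydroxyphenyl)-7-methoxy-8-(3-methylbut-2-enyl)-2,3-dihydro-4H-chromen-4-one, via bis-silyl enol ether 11 (not isolated), via silyloxy epoxide 12 (not isolated)
Conditions: Me3SiOTf (2.4 equiv), Et3N (3 equiv), CH2Cl2, −78 to 0 °C; pentane, cold aq NaHCO3 wash, evaporate; then dimethyldioxirane (1.05 equiv, acetone solution), CH2Cl2, −78 °C; evaporate; then Bu4NF (3.3 equiv), AcOH (4 equiv), THF, 0 °C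
Reagents that add atoms: dimethyldioxirane, CC1(C)OO1
Why: Rubottom oxidation: soft enolisation (silyl triflate and amine) gives the 4-silyloxy-2H-chromene without a free enolate that could open ring C, the dioxirane should attack the electron-rich enol ether (faster than the trialkyl prenyl alkene at −78 °C) on the face anti to the C2 aryl group, so the new C3–O bond is trans to the aryl group (3R), and buffered fluoride opens the silyloxy epoxide to the ketol and frees both phenols without base; trans is also the thermodynamically favoured arrangement.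

**Compound list**

1 | 1-(2,6-dihydroxy-4-methoxyphenyl)ethanone | CC(=O)c1c(O)cc(OC)cc1O | starting material
2 | 1-bromo-3-methylbut-2-ene (prenyl bromide) | CC(C)=CCBr | starting material
3 | 1-[2-hydroxy-4-methoxy-6-(3-methylbut-2-enyloxy)phenyl]ethanone | CC(=O)c1c(O)cc(OC)cc1OCC=C(C)C | intermediate
4 | (E)-3-(dimethylamino)-1-[2-hydroxy-4-methoxy-6-(3-methylbut-2-enyloxy)phenyl]prop-2-en-1-one | CN(C)/C=C/C(=O)c1c(O)cc(OC)cc1OCC=C(C)C | intermediate
5 | 7-methoxy-5-(3-methylbut-2-enyloxy)-4H-chromen-4-one | COc1cc(OCC=C(C)C)c2c(c1)occc2=O | intermediate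
6 | 7-methoxy-6-(2-methylbut-3-en-2-yl)-4H-chromene-4,5(6H)-dione (racemic at C6) | COC1=CC2=C(C(=O)C1C(C)(C)C=C)C(=O)C=CO2 | intermediate
7 | 7-methoxy-8-(3-methylbut-2-enyl)-4H-chromene-4,5(8H)-dione (racemic at C8) | COC1=CC(=O)C2=C(OC=CC2=O)C1CC=C(C)C | intermediate
8 | 5-hydroxy-7-methoxy-8-(3-methylbut-2-enyl)-4H-chromen-4-one | COc1cc(O)c2c(c1CC=C(C)C)occc2=O | intermediate
9 | [4-(tert-butyldimethylsilyloxy)phenyl]boronic acid | CC(C)(C)[Si](C)(C)Oc1ccc(cc1)B(O)O | starting material
10 | (2S)-2-[4-(tert-butyldimethylsilyloxy)phenyl]-5-hydroxy-7-methoxy-8-(3-methylbut-2-enyl)-2,3-dihydro-4H-chromen-4-one | COc1cc(O)c2c(c1CC=C(C)C)O[C@H](c1ccc(O[Si](C)(C)C(C)(C)C)cc1)CC2=O | intermediate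
11 | (2S)-2-[4-(tert-butyldimethylsilyloxy)phenyl]-7-methoxy-8-(3-methylbut-2-enyl)-4,5-bis(trimethylsilyloxy)-2H-chromene | COc1cc(O[Si](C)(C)C)c2c(c1CC=C(C)C)O[C@H](c1ccc(O[Si](C)(C)C(C)(C)C)cc1)C=C2O[Si](C)(C)C | intermediate
12 | (2R,3R,4R)-2-[4-(tert-butyldimethylsilyloxy)phenyl]-3,4-epoxy-7-methoxy-8-(3-methylbut-2-enyl)-4,5-bis(trimethylsilyloxy)-3,4-dihydro-2H-chromene (3,4-epoxide of 11, oxirane oxygen trans to the C2 aryl group) | COc1cc(O[Si](C)(C)C)c2c(c1CC=C(C)C)O[C@H](c1ccc(O[Si](C)(C)C(C)(C)C)cc1)[C@H]3O[C@@]23O[Si](C)(C)C | intermediate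
13 | (2R,3R)-3,5-dihydroxy-2-(4-hydroxyphenyl)-7-methoxy-8-(3-methylbut-2-enyl)-2,3-dihydro-4H-chromen-4-one | COc1cc(O)c2c(c1CC=C(C)C)O[C@H](c1ccc(O)cc1)[C@@H](O)C2=O | target

Total step count: 5. Longest linear sequence: 5 steps (1 to 13; 9 is bought).

**Steps most likely to fail**

Step 5. The dioxirane may also epoxidise the prenyl double bond, or the silyl triflate may ionise the para-oxybenzylic C2–O1 bond and erode the C2 configuration. The fallback sets out from 10 and comes back at 13, and replaces the oxidation of a neutral enol silane by the hydroxylation of a metal enolate with a reagent that leaves isolated alkenes alone. 10 would be silylated at O5 (tert-butyldimethylsilyl triflate, 2,6-lutidine, CH2Cl2, −78 °C) to the bis-silyl ether (2S)-5-(tert-butyldimethylsilyloxy)-2-[4-(tert-butyldimethylsilyloxy)phenyl]-7-methoxy-8-(3-methylbut-2-enyl)-2,3-dihydro-4H-chromen-4-one F1. Its sodium enolate (NaN(SiMe3)2, THF, −78 °C) would be hydroxylated with 3-phenyl-2-(phenylsulfonyl)oxaziridine, anti to the aryl group, to the trans ketol (2R,3R)-5-(tert-butyldimethylsilyloxy)-2-[4-(tert-butyldimethylsilyloxy)phenyl]-3-hydroxy-7-methoxy-8-(3-methylbut-2-enyl)-2,3-dihydro-4H-chromen-4-one F2. Bu4NF/AcOH in THF at 0 °C would then give 13.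

Step 4. The acidic, chelated 5-OH may protonate the aryl–rhodium species faster than it inserts into the electron-rich chromone, so that the boronic acid is lost by protodeboronation and turnover stalls. The fallback sets out from 5 and comes back at 10, and changes the order of events so that the arylation meets no free phenol. The non-phenolic chromone 5 would be arylated with 9 under the conditions of step 4 to (2S)-2-[4-(tert-butyldimethylsilyloxy)phenyl]-7-methoxy-5-(3-methylbut-2-enyloxy)-2,3-dihydro-4H-chromen-4-one F3. The europium-catalysed para-Claisen–Cope shift, known for 5-O-prenyl flavanones, would then be run on F3 and pass through the ortho-dienone (2S)-2-[4-(tert-butyldimethylsilyloxy)phenyl]-7-methoxy-6-(2-methylbut-3-en-2-yl)-2,3-dihydro-4H-chromene-4,5(6H)-dione F4 and the para-dienone (2S)-2-[4-(tert-butyldimethylsilyloxy)phenyl]-7-methoxy-8-(3-methylbut-2-enyl)-2,3-dihydro-4H-chromene-4,5(8H)-dione F5 to give 10.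

Step 3. The tandem shift may stop after the first [3,3] step by enolisation to the 6-(1,1-dimethylallyl) phenol, or the Lewis acid may cleave the prenyl ether. The fallback sets out from 1 and 2 and comes back at 8, and uses no sigmatropic step. Direct C-alkylation of 1 with 2 (10% aq KOH, 0 °C) would give 1-[2,6-dihydroxy-4-methoxy-3-(3-methylbut-2-enyl)phenyl]ethanone F6. The less hindered phenol, the one not flanked by the prenyl group, would be protected (MeOCH2Cl, iPr2NEt, CH2Cl2, 0 °C) to 1-[2-hydroxy-4-methoxy-6-(methoxymethoxy)-3-(3-methylbut-2-enyl)phenyl]ethanone F7. Me2NCH(OMe)2 would give the enaminone (E)-3-(dimethylamino)-1-[2-hydroxy-4-methoxy-6-(methoxymethoxy)-3-(3-methylbut-2-enyl)phenyl]prop-2-en-1-one F8, which dilute acid would close through the only free phenol, the one next to the prenyl group, to 7-methoxy-5-(methoxymethoxy)-8-(3-methylbut-2-enyl)-4H-chromen-4-one F9. HCl in methanol at 40 °C would then remove the acetal and give 8.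

**Further compounds**

F1 | step 5 | (2S)-5-(tert-butyldimethylsilyloxy)-2-[4-(tert-butyldimethylsilyloxy)phenyl]-7-methoxy-8-(3-methylbut-2-enyl)-2,3-dihydro-4H-chromen-4-one | COc1cc(O[Si](C)(C)C(C)(C)C)c2c(c1CC=C(C)C)O[C@H](c1ccc(O[Si](C)(C)C(C)(C)C)cc1)CC2=O
F2 | step 5 | (2R,3R)-5-(tert-butyldimethylsilyloxy)-2-[4-(tert-butyldimethylsilyloxy)phenyl]-3-hydroxy-7-methoxy-8-(3-methylbut-2-enyl)-2,3-dihydro-4H-chromen-4-one | COc1cc(O[Si](C)(C)C(C)(C)C)c2c(c1CC=C(C)C)O[C@H](c1ccc(O[Si](C)(C)C(C)(C)C)cc1)[C@@H](O)C2=O
F3 | step 4 | (2S)-2-[4-(tert-butyldimethylsilyloxy)phenyl]-7-methoxy-5-(3-methylbut-2-enyloxy)-2,3-dihydro-4H-chromen-4-one | COc1cc(OCC=C(C)C)c2c(c1)O[C@H](c1ccc(O[Si](C)(C)C(C)(C)C)cc1)CC2=O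
F4 | step 4 | (2S)-2-[4-(tert-butyldimethylsilyloxy)phenyl]-7-methoxy-6-(2-methylbut-3-en-2-yl)-2,3-dihydro-4H-chromene-4,5(6H)-dione (C6 epimers) | COC1=CC2=C(C(=O)C1C(C)(C)C=C)C(=O)C[C@@H](c1ccc(O[Si](C)(C)C(C)(C)C)cc1)O2
F5 | step 4 | (2S)-2-[4-(tert-butyldimethylsilyloxy)phenyl]-7-methoxy-8-(3-methylbut-2-enyl)-2,3-dihydro-4H-chromene-4,5(8H)-dione (C8 epimers) | COC1=CC(=O)C2=C(O[C@H](c3ccc(O[Si](C)(C)C(C)(C)C)cc3)CC2=O)C1CC=C(C)C
F6 | step 3 | 1-[2,6-dihydroxy-4-methoxy-3-(3-methylbut-2-enyl)phenyl]ethanone | CC(=O)c1c(O)cc(OC)c(CC=C(C)C)c1O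
F7 | step 3 | 1-[2-hydroxy-4-methoxy-6-(methoxymethoxy)-3-(3-methylbut-2-enyl)phenyl]ethanone | CC(=O)c1c(OCOC)cc(OC)c(CC=C(C)C)c1O
F8 | step 3 | (E)-3-(dimethylamino)-1-[2-hydroxy-4-methoxy-6-(methoxymethoxy)-3-(3-methylbut-2-enyl)phenyl]prop-2-en-1-one | CN(C)/C=C/C(=O)c1c(OCOC)cc(OC)c(CC=C(C)C)c1O
F9 | step 3 | 7-methoxy-5-(methoxymethoxy)-8-(3-methylbut-2-enyl)-4H-chromen-4-one | COc1cc(OCOC)c2c(c1CC=C(C)C)occc2=O
A1 | direct plan | 1-(2,6-dihydroxy-4-methoxyphenyl)ethanone | CC(=O)c1c(O)cc(OC)cc1O
A2 | direct plan | 1-[2-hydroxy-4-methoxy-6-(3-methylbut-2-enyloxy)phenyl]ethanone | CC(=O)c1c(O)cc(OC)cc1OCC=C(C)C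
A3 | direct plan | 2-chloro-1-[4-methoxy-2-(3-methylbut-2-enyloxy)-6-(triisopropylsilyloxy)phenyl]ethanone | ClCC(=O)c1c(O[Si](C(C)C)(C(C)C)C(C)C)cc(OC)cc1OCC=C(C)C
A4 | direct plan | 4-(tert-butyldimethylsilyloxy)benzaldehyde | O=Cc1ccc(O[Si](C)(C)C(C)(C)C)cc1
A5 | direct plan | [(2R,3S)-3-(4-hydroxyphenyl)oxiran-2-yl][2-hydroxy-4-methoxy-6-(3-methylbut-2-enyloxy)phenyl]methanone | O=C(c1c(O)cc(OC)cc1OCC=C(C)C)[C@@H]1O[C@H]1c1ccc(O)cc1
A6 | direct plan | (2R,3R)-3-hydroxy-2-(4-hydroxyphenyl)-7-methoxy-5-(3-methylbut-2-enyloxy)-2,3-dihydro-4H-chromen-4-one | COc1cc(OCC=C(C)C)c2c(c1)O[C@H](c1ccc(O)cc1)[C@@H](O)C2=O
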